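**Retrosynthetic overview**
- Feature: in the benzene ring of the indole, C4(Br)–C5(H)–C6(Br)–C7(H) alternates Br/H in the same way as C3–C4–C5–C6 of 3,5-dibromo-2-pyrone. Only the fusion carbons C3a and C7a have to come from another fragment.
- Last disconnection: C2–Br, made by C–H borylation of 4,6-dibromoindole at C2 and copper-mediated ipso-bromination. The pyrrole ring is traced back to an indoline (Boc removal first, then dehydrogenation).
- Key disconnection: C7–C7a and C3a–C4 are cut together. The pyrone ring becomes the benzene ring by (4+2) cycloaddition to the C=C of an N-Boc-3-silyloxy-2-pyrroline, followed by loss of CO2 and silanol.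
- Precursors: the pyrone comes from coumalic acid. The enol ether is made regiospecifically from N-Boc-2,3-dihydropyrrole (epoxidation/methanolysis, silylation, loss of MeOH), because enolising the 3-pyrrolidinone can place the double bond on either side.
- Ring order: the five-membered N-ring is bought, the benzene ring is built on it from the pyrone ring, and the pyrrole is aromatised afterwards.

Key step: step 4

Assumption: the target is achiral and every stereocentre in the saturated intermediates is transient, so racemic material is used and each SMILES shows one enantiomer of the main relative configuration.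

**Step 1**
Reactants: 1 coumalic acid (2-oxo-2H-pyran-5-carboxylic acid)
Product: 2 3,5-dibromo-2H-pyran-2-one
Conditions: NBS (2.5 equiv), Bu4NBr (cat.), CHCl3, 50 °C
Reagents that add atoms: N-bromosuccinimide, O=C1CCC(=O)N1Br
Why: Hunsdiecker-type bromodecarboxylation replaces the C5 carboxyl group by bromine and electrophilic bromination (addition–elimination) takes the remaining enol-like position C3, a known one-flask preparation of this pyrone.

**Step 2**
Reactants: 3 tert-butyl 2,3-dihydro-1H-pyrrole-1-carboxylate
Product: 4 tert-butyl trans-3-hydroxy-2-methoxypyrrolidine-1-carboxylate (racemic)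
Conditions: mCPBA (1.1 equiv), MeOH, −10 → 0 °C
Reagents that add atoms: meta-chloroperoxybenzoic acid, O=C(OO)c1cccc(Cl)c1; methanol, CO
Why: Prilezhaev epoxidation of the electron-rich enecarbamate and in situ methanolysis of the labile amino epoxide through its N-acyliminium ion put the oxygen unambiguously on C3, with methanol adding mainly anti to the new hydroxyl (trans), and both stereocentres are erased in step 3.

**Step 3**
Reactants: 4 tert-butyl trans-3-hydroxy-2-methoxypyrrolidine-1-carboxylate; 5 tert-butyldimethylsilyl trifluoromethanesulfonate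
Product: 7 tert-butyl 4-[(tert-butyldimethylsilyl)oxy]-2,3-dihydro-1H-pyrrole-1-carboxylate, via silyl ether 6 (not isolated)
Conditions: 5 (1.1 equiv), i-Pr2NEt (3.5 equiv), CH2Cl2, −78 → 0 °C; then TMSOTf (1.2 equiv), 0 °C; NaHCO3 quench; Et3N-deactivated silica
Reagents that add atoms: tert-butyldimethylsilyl trifluoromethanesulfonate (5), CC(C)(C)[Si](C)(C)OS(=O)(=O)C(F)(F)F
Why: O-silylation followed by silyl-triflate ionisation of the N,O-acetal gives an N-acyliminium ion whose only β-hydrogen sits on C3, so the amine-mediated E1-type elimination (the known α-methoxycarbamate to enecarbamate conversion) can give only the 2,3-double-bond isomer.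

**Step 4**
Reactants: 2 3,5-dibromo-2H-pyran-2-one; 7 tert-butyl 4-[(tert-butyldimethylsilyl)oxy]-2,3-dihydro-1H-pyrrole-1-carboxylate
Product: 10 tert-butyl 4,6-dibromoindoline-1-carboxylate, via bridged lactone 8 (not isolated), via silyloxy cyclohexadiene 9 (not isolated)
Conditions: 7 (1.5 equiv), 2,6-di-tert-butylpyridine (10 mol %), o-xylene, 110 °C, then 145 °C; then PPTS (20 mol %), 80 °C
Reagents that add atoms: none
Why: The electron-poor diene C3=C4–C5=C6 of 2 and the electron-rich C=C of 7 combine in an inverse-demand Diels–Alder reaction, and the closest known chemistry is the cycloaddition of 3,5-dibromo-2-pyrone to silyl enol ethers (silyloxy carbon ending next to the C–Br bridgehead) together with the pyrone-to-arene conversion by CO2 extrusion and elimination. The six-membered carbocycle is closed intermolecularly in one concerted but asynchronous (4+2) event, in which the leading bond joins the two unhindered CH termini (the N-bearing carbon of 7, β to the silyloxy donor, and the vinylogous acceptor carbon C6 of 2) to make C7–C7a, and the lagging bond joins the silyloxy carbon to C3(Br) to make C3a–C4. Retro-(4+2) loss of CO2 from 8 leaves 9 with both bromines on sp2 carbons and no hydrogen on C3a, so the only aromatising exit is loss of tert-butyldimethylsilanol across C3a–C7a, which PPTS completes through the arenium-type cation at C3a. The four stereocentres of 8 (suprafacial addition, hence cis ring fusion, endo/exo mixture) are all erased, so 10 has none and no facial or endo/exo control is needed. The selectivity that is needed is regiochemical: the silyloxy oxygen must outrank the nitrogen, whose lone pair is shared with the Boc carbonyl, and the tertiary oxocarbenium character and low steric demand of the favoured transition state work in the same direction, whereas the reverse orientation would give the 5,7-dibromo isomer. Double-bond purity of 7 matters equally, because the 2,5-dihydro isomer would lead to an isoindoline, hence the regiospecific preparation and the hindered base that traps adventitious HBr.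

**Step 5**
Reactants: 10 tert-butyl 4,6-dibromoindoline-1-carboxylate
Product: 11 4,6-dibromoindoline
Conditions: TFA/CH2Cl2 1:3, 0 °C → rt; aq. NaHCO3 work-up
Reagents that add atoms: none
Why: Acidolysis of the tert-butyl carbamate (loss of isobutene and CO2) is placed before the oxidation because an N-acylated, dibrominated indoline is a poor hydride donor toward quinones, and aryl bromides are inert to TFA.

**Step 6**
Reactants: 11 4,6-dibromoindoline
Product: 12 4,6-dibromo-1H-indole
Conditions: DDQ (1.05 equiv), CH2Cl2, 0 °C → rt
Reagents that add atoms: none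
Why: Quinone dehydrogenation (hydride abstraction from C2 assisted by the free nitrogen lone pair, then proton loss from C3) aromatises N–H indolines quickly under mild conditions and does not touch the C–Br bonds.

**Step 7**
Reactants: 12 4,6-dibromo-1H-indole
Product: 13 4,6-dibromo-2-(4,4,5,5-tetramethyl-1,3,2-dioxaborolan-2-yl)-1H-indole
Conditions: [Ir(OMe)(cod)]2 (1.5 mol %), dtbpy (3 mol %), B2pin2 (1.1 equiv), THF, 60 °C
Reagents that add atoms: bis(pinacolato)diboron, CC1(C)OB(OC1(C)C)B1OC(C)(C)C(C)(C)O1
Why: Iridium-catalysed aromatic C–H borylation of N–H indoles prefers C2, and here C5 and C7 are shielded by ortho bromines and C3 by the peri bromine at C4, while the trivalent iridium trisboryl catalyst leaves aryl bromides intact.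

**Step 8**
Reactants: 13 4,6-dibromo-2-(4,4,5,5-tetramethyl-1,3,2-dioxaborolan-2-yl)-1H-indole
Product: 14 2,4,6-tribromo-1H-indole
Conditions: CuBr2 (3 equiv), MeOH/H2O 1:1, 80 °C, sealed vessel, dark
Reagents that add atoms: CuBr2, [Cu+2].[Br-].[Br-]
Why: Copper-mediated ipso-bromodeboronation of an aryl pinacol boronate (transmetalation to divalent copper, oxidation by a second CuBr2 to a trivalent arylcopper bromide, C–Br reductive elimination) puts bromine exactly where boron sat, whereas electrophilic bromine sources would attack C3.

**Compound list**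
1 | coumalic acid | O=C(O)c1ccc(=O)oc1 | starting material
2 | 3,5-dibromo-2H-pyran-2-one | O=c1occ(Br)cc1Br | intermediate
3 | tert-butyl 2,3-dihydro-1H-pyrrole-1-carboxylate | CC(C)(C)OC(=O)N1CCC=C1 | starting material
4 | tert-butyl trans-3-hydroxy-2-methoxypyrrolidine-1-carboxylate (racemic) | CO[C@H]1[C@H](O)CCN1C(=O)OC(C)(C)C | intermediate
5 | tert-butyldimethylsilyl trifluoromethanesulfonate | CC(C)(C)[Si](C)(C)OS(=O)(=O)C(F)(F)F | starting material
6 | tert-butyl trans-3-[(tert-butyldimethylsilyl)oxy]-2-methoxypyrrolidine-1-carboxylate (racemic, not isolated) | CO[C@H]1[C@H](O[Si](C)(C)C(C)(C)C)CCN1C(=O)OC(C)(C)C | intermediate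
7 | tert-butyl 4-[(tert-butyldimethylsilyl)oxy]-2,3-dihydro-1H-pyrrole-1-carboxylate | CC(C)(C)OC(=O)N1CCC(O[Si](C)(C)C(C)(C)C)=C1 | intermediate
8 | bridged lactone cycloadduct (indole numbering: C4(Br) and C7(H) bridged by C(=O)–O with the carbonyl on C4, C5=C6(Br) alkene, cis-fused N-Boc pyrrolidine, OTBS on C3a; racemic; drawn with OTBS syn to the alkene bridge, the other diastereomer converges; not isolated) | O=C1O[C@H]2C(Br)=C[C@]1(Br)[C@@]1(O[Si](C)(C)C(C)(C)C)CCN(C(=O)OC(C)(C)C)[C@@H]21 | intermediate
9 | tert-butyl cis-4,6-dibromo-3a-[(tert-butyldimethylsilyl)oxy]-2,3,3a,7a-tetrahydro-1H-indole-1-carboxylate (racemic, not isolated) | CC(C)(C)OC(=O)N1CC[C@]2(O[Si](C)(C)C(C)(C)C)C(Br)=CC(Br)=C[C@H]12 | intermediate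
10 | tert-butyl 4,6-dibromoindoline-1-carboxylate | CC(C)(C)OC(=O)N1CCc2c(Br)cc(Br)cc21 | intermediate
11 | 4,6-dibromoindoline | Brc1cc(Br)c2CCNc2c1 | intermediate
12 | 4,6-dibromo-1H-indole | Brc1cc(Br)c2cc[nH]c2c1 | intermediate
13 | 4,6-dibromo-2-(4,4,5,5-tetramethyl-1,3,2-dioxaborolan-2-yl)-1H-indole | CC1(C)OB(OC1(C)C)c1cc2c(Br)cc(Br)cc2[nH]1 | intermediate
14 | 2,4,6-tribromo-1H-indole | Brc1cc(Br)c2cc(Br)[nH]c2c1 | target

**Total step count:** 8. **Longest linear sequence:** 7 (steps 2–8, from 3). The pyrone branch adds step 1.

**Steps most likely to fail**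

**Step 4.** The carbamate nitrogen may compete with the silyloxy group as the directing donor, so that the cycloaddition leaks into the reverse orientation. The long heating that a trisubstituted dienophile needs may also erode the Boc group.

The fallback sets out from 2 and returns at 11. The dienophile is redesigned with a sulfonamide nitrogen, which is a weaker π-donor and is thermally robust.
- Purchased 1-tosyl-2,5-dihydro-1H-pyrrole is isomerised with RuHCl(CO)(PPh3)3 in hot toluene to 1-tosyl-2,3-dihydro-1H-pyrrole F1.
- mCPBA in methanol gives trans-2-methoxy-1-tosylpyrrolidin-3-ol F2.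
- 5 and i-Pr2NEt give trans-3-[(tert-butyldimethylsilyl)oxy]-2-methoxy-1-tosylpyrrolidine F3. TMSOTf then removes methanol from it to leave 4-[(tert-butyldimethylsilyl)oxy]-1-tosyl-2,3-dihydro-1H-pyrrole F4.
- Heating F4 with 2 as in step 4 should pass through the N-tosyl bridged lactone F5 and the N-tosyl silyloxy cyclohexadiene F6 to 4,6-dibromo-1-tosylindoline F7.
- Acidolysis of this electron-poor N-aryl sulfonamide with TfOH in 1,2-dichloroethane at 90 °C leaves aryl bromides alone and gives 11.

**Step 8.** In hot aqueous methanol the heteroaryl boronate may protodeboronate. CuBr2 may also brominate C3 oxidatively, and the HBr that is released may degrade the acid-sensitive N–H 2-bromoindole.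

The fallback sets out from 13 and returns at 14. The C–B bond is turned into C–O instead of C–Br.
- NaBO3·4H2O in THF/water oxidises 13, and the product settles as its lactam tautomer 4,6-dibromoindolin-2-one F8.
- Deoxybromination with POBr3 and imidazole in 1,2-dichloroethane at 80 °C is the known oxindole to 2-bromoindole conversion. It gives 14 under non-oxidising conditions in which C3 cannot be brominated.

**Step 3.** The silyl triflate may attack the Boc group, ionisation of the N,O-acetal may stay incomplete, and the enol ether may hydrolyse or suffer acid-catalysed double-bond drift during isolation.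

The fallback sets out from 4 and returns at 7.
- PPTS in warm toluene removes methanol from 4, and the resulting enol tautomerises to tert-butyl 3-oxopyrrolidine-1-carboxylate F9. This ketone is also commercially available.
- Soft enolisation of F9 with 5 and Et3N in CH2Cl2 is left to equilibrate at room temperature. It gives 7 beside tert-butyl 3-[(tert-butyldimethylsilyl)oxy]-2,5-dihydro-1H-pyrrole-1-carboxylate F10, which is removed by chromatography on Et3N-deactivated silica.

**Further compounds**
F1 | step 4 | 1-tosyl-2,3-dihydro-1H-pyrrole | Cc1ccc(cc1)S(=O)(=O)N1CCC=C1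
F2 | step 4 | trans-2-methoxy-1-tosylpyrrolidin-3-ol (racemic) | CO[C@H]1[C@H](O)CCN1S(=O)(=O)c1ccc(C)cc1
F3 | step 4 | trans-3-[(tert-butyldimethylsilyl)oxy]-2-methoxy-1-tosylpyrrolidine (racemic) | CO[C@H]1[C@H](O[Si](C)(C)C(C)(C)C)CCN1S(=O)(=O)c1ccc(C)cc1
F4 | step 4 | 4-[(tert-butyldimethylsilyl)oxy]-1-tosyl-2,3-dihydro-1H-pyrrole | Cc1ccc(cc1)S(=O)(=O)N1CCC(O[Si](C)(C)C(C)(C)C)=C1
F5 | step 4 | N-tosyl bridged lactone (N-tosyl analogue of 8, racemic) | O=C1O[C@H]2C(Br)=C[C@]1(Br)[C@@]1(O[Si](C)(C)C(C)(C)C)CCN(S(=O)(=O)c3ccc(C)cc3)[C@@H]21
F6 | step 4 | N-tosyl silyloxy cyclohexadiene (N-tosyl analogue of 9, racemic) | Cc1ccc(cc1)S(=O)(=O)N1CC[C@]2(O[Si](C)(C)C(C)(C)C)C(Br)=CC(Br)=C[C@H]12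
F7 | step 4 | 4,6-dibromo-1-tosylindoline | Cc1ccc(cc1)S(=O)(=O)N1CCc2c(Br)cc(Br)cc21
F8 | step 8 | 4,6-dibromoindolin-2-one | O=C1Cc2c(Br)cc(Br)cc2N1
F9 | step 3 | tert-butyl 3-oxopyrrolidine-1-carboxylate | CC(C)(C)OC(=O)N1CCC(=O)C1
F10 | step 3 | tert-butyl 3-[(tert-butyldimethylsilyl)oxy]-2,5-dihydro-1H-pyrrole-1-carboxylate | CC(C)(C)OC(=O)N1CC=C(O[Si](C)(C)C(C)(C)C)C1
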